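**Retrosynthetic overview**
1. C3′ stereocentre: set in the last step by enantioselective mono-transfer hydrogenation of achiral, C2h-symmetric rhodoxanthin 16 (new step).
2. C15–C15′: Stille coupling of two copies of one C20 half (stannane 12 and its iodide 13), then ketal removal.
3. C10=C11 by HWE with the stannyl C6 phosphonate 11; C8=C9 by Wittig with formyl ylide 6; C6=C7 by ethynylation and Meyer–Schuster rearrangement of ketoisophorone mono-ketal 2.
4. Rings: none is formed in the route. Both six-membered rings come intact from ketoisophorone 1, are carried as identical halves, and are made different only in step 12.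

Assumption: the target is taken as drawn (all-E polyene, 6E,6′E, 3′S); compounds that give carbon atoms to the target carry numbers, other atom-giving reagents are named with SMILES in their step.

**Route**

Step 1
Reactants: 1 ketoisophorone (2,6,6-trimethylcyclohex-2-ene-1,4-dione)
Product: 2 7,9,9-trimethyl-1,4-dioxaspiro[4.5]dec-6-en-8-one (ketoisophorone 4-ethylene ketal)
Conditions: HOCH2CH2OH (1.2 equiv), p-TsOH·H2O (2 mol%), benzene, reflux, Dean–Stark
Reagents that add atoms: ethylene glycol, OCCO
Why: Acid-catalysed ketalisation takes only the unhindered C4 carbonyl, while the C1 carbonyl between CMe2 and C(Me)= stays free and the C=C stays conjugated to it.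

Step 2
Reactants: 2 ketoisophorone 4-ethylene ketal; 3 ethynylmagnesium bromide
Product: 4 rac-8-ethynyl-7,9,9-trimethyl-1,4-dioxaspiro[4.5]dec-6-en-8-ol
Conditions: 3 (2 equiv, 0.5 M in THF), THF, 0 °C to rt; then H2O
Reagents that add atoms: none
Why: Grignard 1,2-addition to a ketone that cannot enolise (no α-H, γ-carbon is the ketal carbon); the racemic carbinol centre is erased in step 3.

Step 3
Reactants: 4 rac-ethynyl carbinol
Product: 5 (2E)-(7,9,9-trimethyl-1,4-dioxaspiro[4.5]dec-6-en-8-ylidene)acetaldehyde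
Conditions: MoO2(acac)2 (2 mol%), Ph3PAuCl (2 mol%), AgOTf (2 mol%), toluene, rt
Reagents that add atoms: none
Why: Meyer–Schuster rearrangement ([3,3] shift of the propargylic molybdate to the allenyl ester with Au-activation of the alkyne, then allenol-to-enal tautomerisation); a Rupe pathway is impossible because neither neighbour of the carbinol carbon carries H, and the E isomer (CHO on the CMe2 side) is taken by chromatography while the minor Z isomer is re-equilibrated.

Step 4
Reactants: 5 (E)-ylidene acetaldehyde; 6 2-(triphenylphosphoranylidene)propanal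
Product: 7 (2E,4E)-2-methyl-4-(7,9,9-trimethyl-1,4-dioxaspiro[4.5]dec-6-en-8-ylidene)but-2-enal
Conditions: 6 (1.3 equiv), toluene, 90 °C
Reagents that add atoms: none
Why: Wittig olefination with a stabilised formyl ylide gives the E trisubstituted C8=C9 bond and stops after one homologation because the α-methyl enal formed is less reactive than 5.

Step 5
Reactants: 8 (E)-3-methylpent-2-en-4-yn-1-ol
Product: 9 (2E,4E)-3-methyl-5-(tributylstannyl)penta-2,4-dien-1-ol
Conditions: Bu3SnH (1.1 equiv), PdCl2(PPh3)2 (2 mol%), THF, 0 °C to rt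
Reagents that add atoms: tributyltin hydride, CCCC[SnH](CCCC)CCCC
Why: Pd-catalysed hydrostannation adds Sn–H syn across the terminal alkyne with tin on the terminal carbon (E); the minor internal regioisomer is removed by chromatography.

Step 6
Reactants: 9 stannyl dienol
Product: 10 tributyl[(1E,3E)-5-bromo-3-methylpenta-1,3-dien-1-yl]stannane
Conditions: CBr4, PPh3, CH2Cl2, −20 to 0 °C
Reagents that add atoms: carbon tetrabromide, BrC(Br)(Br)Br
Why: Appel bromination displaces the oxyphosphonium group by SN2 at the primary allylic carbon under neutral conditions that the vinylstannane tolerates.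

Step 7
Reactants: 10 stannyl dienyl bromide
Product: 11 diethyl [(2E,4E)-3-methyl-5-(tributylstannyl)penta-2,4-dien-1-yl]phosphonate
Conditions: P(OEt)3 (neat), 90 °C
Reagents that add atoms: triethyl phosphite, CCOP(OCC)OCC
Why: Michaelis–Arbuzov reaction of a primary allylic bromide; the C–Sn bond and both E double bonds are unaffected by neutral phosphite.

Step 8
Reactants: 7 retro-C14 dienal; 11 stannyl C6 phosphonate
Product: 12 tributyl[(1E,3E,5E,7E,9E)-3,7-dimethyl-9-(7,9,9-trimethyl-1,4-dioxaspiro[4.5]dec-6-en-8-ylidene)nona-1,3,5,7-tetraen-1-yl]stannane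
Conditions: NaHMDS (1.05 equiv), THF, −78 to 0 °C; basic alumina chromatography
Reagents that add atoms: none
Why: Horner–Wadsworth–Emmons olefination of the dienyl phosphonate anion with the enal gives the E C10=C11 bond; ketal and vinylstannane are stable to the amide base at low temperature.

Step 9
Reactants: 12 C20 stannane (half of the batch)
Product: 13 (8E)-8-[(2E,4E,6E,8E)-9-iodo-3,7-dimethylnona-2,4,6,8-tetraen-1-ylidene]-7,9,9-trimethyl-1,4-dioxaspiro[4.5]dec-6-ene
Conditions: I2 (1.0 equiv), NaHCO3 (solid), CH2Cl2, −20 °C, dark; used at once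
Reagents that add atoms: iodine, II
Why: Iododestannylation is an electrophilic ipso substitution of the C–Sn bond with retention of the E geometry, and one equivalent of iodine at low temperature in the dark leaves the polyene intact.

Step 10
Reactants: 12 C20 stannane; 13 C20 iodide
Product: 14 (6E,6′E)-3,3:3′,3′-bis(ethylenedioxy)-4′,5′-didehydro-4,5′-retro-β,β-carotene (rhodoxanthin bis(ethylene ketal))
Conditions: Pd2(dba)3 (2.5 mol%), AsPh3 (20 mol%), NMP, rt, dark
Reagents that add atoms: none
Why: Stille cross-coupling with retention at both sp2 carbons forms the central C15–C15′ single bond; both partners carry the same skeleton, so any homocoupling gives the same product.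

Step 11
Reactants: 14 rhodoxanthin bis(ethylene ketal)
Product: 16 (6E,6′E)-rhodoxanthin, via rhodoxanthin mono(ethylene ketal) 15 (not isolated)
Conditions: oxalic acid (cat.), THF/H2O 4:1, rt, dark; crystallise from CH2Cl2/MeOH
Reagents that add atoms: water, O
Why: Acid-catalysed ketal hydrolysis is fast because each oxocarbenium ion is conjugated with the polyene; the dienone is acid-stable, and crystallisation is used to collect the (6E,6′E) isomer while the mother liquor is re-equilibrated with a trace of I2.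

Step 12
Reactants: 16 (6E,6′E)-rhodoxanthin
Product: 17 (3′S,6E,6′E)-3′-hydroxy-4′,5′-didehydro-4,5′-retro-β,β-caroten-3-one (eschscholtzxanthone, the target)
Conditions: RuCl(p-cymene)[(S,S)-TsDPEN] (3 mol%), HCO2H/Et3N 1:2 (1.0 equiv HCO2H, syringe pump), CH2Cl2, 0 °C, Ar, dark; stop at about 65% conversion (HPLC); chromatography, then crystallisation
Reagents that add atoms: none
Why: Proposed new method: enantioselective mono-transfer hydrogenation of a C2h-symmetric vinylogous quinone, in which the Ru–H/N–H form of the catalyst (made from formate with loss of CO2) passes hydride and proton to one C3=O through the six-membered outer-sphere transition state that needs the carbonyl oxygen as proton acceptor and so reduces C=O 1,2 and leaves the twelve conjugated C=C bonds alone; the carbonyl sits in the same local setting as C4=O of 4-oxoisophorone (CH=C(Me) on one side, CH2–CMe2 on the other), so the CH/π contact between the η6-arene and the C4=C5 unit should put hydride on the Re face and give 3′S with the (S,S) ligand, the usual sense for alkenyl and aryl ketones; the first reduction should beat the second by a statistical factor of two and because the mono-alcohol has lost the second through-conjugated acceptor, formate is limiting, the amine-rich medium protects the ionisable allylic alcohol, and unreacted 16 and over-reduced diol (after MnO2 re-oxidation) are recycled; closest known reaction type: Noyori–Ikariya Ru/TsDPEN asymmetric transfer hydrogenation of 4-oxoisophorone to 4-hydroxyisophorone and of conjugated enones and ynones.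

**Compound list**
1 | ketoisophorone (2,6,6-trimethylcyclohex-2-ene-1,4-dione) | CC1=CC(=O)CC(C)(C)C1=O | starting material
2 | 7,9,9-trimethyl-1,4-dioxaspiro[4.5]dec-6-en-8-one | CC1=CC2(OCCO2)CC(C)(C)C1=O | intermediate
3 | ethynylmagnesium bromide | C#C[Mg]Br | starting material
4 | rac-8-ethynyl-7,9,9-trimethyl-1,4-dioxaspiro[4.5]dec-6-en-8-ol | CC1=CC2(OCCO2)CC(C)(C)C1(O)C#C | intermediate
5 | (2E)-(7,9,9-trimethyl-1,4-dioxaspiro[4.5]dec-6-en-8-ylidene)acetaldehyde | CC1=CC2(OCCO2)CC(C)(C)\C1=C/C=O | intermediate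
6 | 2-(triphenylphosphoranylidene)propanal | CC(C=O)=P(c1ccccc1)(c1ccccc1)c1ccccc1 | starting material
7 | (2E,4E)-2-methyl-4-(7,9,9-trimethyl-1,4-dioxaspiro[4.5]dec-6-en-8-ylidene)but-2-enal | CC1=CC2(OCCO2)CC(C)(C)\C1=C/C=C(C)/C=O | intermediate
8 | (E)-3-methylpent-2-en-4-yn-1-ol | C#C/C(C)=C/CO | starting material
9 | (2E,4E)-3-methyl-5-(tributylstannyl)penta-2,4-dien-1-ol | OC/C=C(C)/C=C/[Sn](CCCC)(CCCC)CCCC | intermediate
10 | tributyl[(1E,3E)-5-bromo-3-methylpenta-1,3-dien-1-yl]stannane | BrC/C=C(C)/C=C/[Sn](CCCC)(CCCC)CCCC | intermediate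
11 | diethyl [(2E,4E)-3-methyl-5-(tributylstannyl)penta-2,4-dien-1-yl]phosphonate | CCOP(=O)(OCC)C/C=C(C)/C=C/[Sn](CCCC)(CCCC)CCCC | intermediate
12 | tributyl[(1E,3E,5E,7E,9E)-3,7-dimethyl-9-(7,9,9-trimethyl-1,4-dioxaspiro[4.5]dec-6-en-8-ylidene)nona-1,3,5,7-tetraen-1-yl]stannane | CC1=CC2(OCCO2)CC(C)(C)\C1=C/C=C(C)/C=C/C=C(C)/C=C/[Sn](CCCC)(CCCC)CCCC | intermediate
13 | (8E)-8-[(2E,4E,6E,8E)-9-iodo-3,7-dimethylnona-2,4,6,8-tetraen-1-ylidene]-7,9,9-trimethyl-1,4-dioxaspiro[4.5]dec-6-ene | CC1=CC2(OCCO2)CC(C)(C)\C1=C/C=C(C)/C=C/C=C(C)/C=C/I | intermediate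
14 | (6E,6′E)-3,3:3′,3′-bis(ethylenedioxy)-4′,5′-didehydro-4,5′-retro-β,β-carotene (rhodoxanthin bis(ethylene ketal)) | CC1=CC2(OCCO2)CC(C)(C)\C1=C/C=C(C)/C=C/C=C(C)/C=C/C=C/C(C)=C/C=C/C(C)=C/C=C3/C(C)=CC4(OCCO4)CC3(C)C | intermediate
15 | (6E,6′E)-3′,3′-ethylenedioxy-4′,5′-didehydro-4,5′-retro-β,β-caroten-3-one (rhodoxanthin mono(ethylene ketal)) | CC1=CC2(OCCO2)CC(C)(C)\C1=C/C=C(C)/C=C/C=C(C)/C=C/C=C/C(C)=C/C=C/C(C)=C/C=C3/C(C)=CC(=O)CC3(C)C | intermediate (not isolated)
16 | (6E,6′E)-rhodoxanthin (4′,5′-didehydro-4,5′-retro-β,β-carotene-3,3′-dione) | CC1=CC(=O)CC(C)(C)\C1=C/C=C(C)/C=C/C=C(C)/C=C/C=C/C(C)=C/C=C/C(C)=C/C=C1/C(C)=CC(=O)CC1(C)C | intermediate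
17 | (3′S,6E,6′E)-3′-hydroxy-4′,5′-didehydro-4,5′-retro-β,β-caroten-3-one (eschscholtzxanthone) | CC1=CC(=O)CC(C)(C)\C1=C/C=C(C)/C=C/C=C(C)/C=C/C=C/C(C)=C/C=C/C(C)=C/C=C1/C(C)=C[C@@H](O)CC1(C)C | target

**Step count**
Total: 12 steps. Longest linear sequence: 9 steps (steps 1, 2, 3, 4, 8, 9, 10, 11, 12).

**Three steps most likely to fail**

Step 12 (the new step). The risks are over-reduction to the diol, 1,n-reduction of the quinoid polyene, and an ee or sense of induction that differs from the model. The fallback uses known chemistry only: the stereocentre is bought first and the two ends are made different before the coupling. It sets out from 1, uses 3, 6, 11 and iodide 13 of the main route, and comes back at 17. Ketoisophorone 1 is reduced at the C4 carbonyl by the established Ru/TsDPEN transfer hydrogenation in iPrOH (the catalyst enantiomer that gives the S alcohol) to (S)-4-hydroxy-2,6,6-trimethylcyclohex-2-en-1-one F1. TBSCl and imidazole give (S)-4-(tert-butyldimethylsilyloxy)-2,6,6-trimethylcyclohex-2-en-1-one F2. Addition of 3 (CeCl3, THF, −78 °C) gives (4S)-4-(tert-butyldimethylsilyloxy)-1-ethynyl-2,6,6-trimethylcyclohex-2-en-1-ol F3 as both carbinol epimers, which converge. Meyer–Schuster rearrangement as in step 3 gives (2E)-[(4S)-4-(tert-butyldimethylsilyloxy)-2,6,6-trimethylcyclohex-2-en-1-ylidene]acetaldehyde F4. Wittig reaction with 6 gives (2E,4E)-4-[(4S)-4-(tert-butyldimethylsilyloxy)-2,6,6-trimethylcyclohex-2-en-1-ylidene]-2-methylbut-2-enal F5. HWE reaction with 11 gives tributyl[(1E,3E,5E,7E,9E)-9-[(4S)-4-(tert-butyldimethylsilyloxy)-2,6,6-trimethylcyclohex-2-en-1-ylidene]-3,7-dimethylnona-1,3,5,7-tetraen-1-yl]stannane F6. Stille coupling of this stannane with iodide 13 under the conditions of step 10 gives (3′S,6E,6′E)-3′-(tert-butyldimethylsilyloxy)-3,3-ethylenedioxy-4′,5′-didehydro-4,5′-retro-β,β-carotene F7. Brief treatment with oxalic acid in wet THF at 0 °C removes the ketal and gives (3′S,6E,6′E)-3′-(tert-butyldimethylsilyloxy)-4′,5′-didehydro-4,5′-retro-β,β-caroten-3-one F8. TBAF buffered with AcOH in THF at 0 °C then gives 17.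

Step 3. The carbinol is hindered and both allylic and propargylic, so the oxo-metal catalyst may give allylic 1,3-transposition instead, or a poor E/Z ratio. The fallback sets out from 2 and comes back at 5, with no alkyne and no oxo-metal catalyst. (Z)-2-Ethoxyvinyllithium (from (Z)-1-ethoxy-2-(tributylstannyl)ethene and n-BuLi, THF, −78 °C) adds to 2 to give 8-[(Z)-2-ethoxyethenyl]-7,9,9-trimethyl-1,4-dioxaspiro[4.5]dec-6-en-8-ol F9. PPTS in wet THF at 0 °C then triggers allylic transposition with loss of ethanol to enal 5 (the known β-alkoxyvinyl carbinol to enal two-carbon homologation).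

Step 9. Iodine may add to or isomerise the hexaene, and iodide 13 is light-sensitive. The fallback sets out from 12 and comes back at 14 without passing through 13 and without a new compound (F0). Copper(II)-mediated oxidative homocoupling of the vinylstannane (CuCl2, DMF, rt) joins two molecules of 12 at C15 directly, which is the wanted outcome because the coupling is symmetric.

**Further compounds**
F1 | step 12 | (S)-4-hydroxy-2,6,6-trimethylcyclohex-2-en-1-one | CC1=C[C@@H](O)CC(C)(C)C1=O
F2 | step 12 | (S)-4-(tert-butyldimethylsilyloxy)-2,6,6-trimethylcyclohex-2-en-1-one | CC1=C[C@@H](O[Si](C)(C)C(C)(C)C)CC(C)(C)C1=O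
F3 | step 12 | (4S)-4-(tert-butyldimethylsilyloxy)-1-ethynyl-2,6,6-trimethylcyclohex-2-en-1-ol (both C1 epimers) | CC1=C[C@@H](O[Si](C)(C)C(C)(C)C)CC(C)(C)C1(O)C#C
F4 | step 12 | (2E)-[(4S)-4-(tert-butyldimethylsilyloxy)-2,6,6-trimethylcyclohex-2-en-1-ylidene]acetaldehyde | CC1=C[C@@H](O[Si](C)(C)C(C)(C)C)CC(C)(C)\C1=C/C=O
F5 | step 12 | (2E,4E)-4-[(4S)-4-(tert-butyldimethylsilyloxy)-2,6,6-trimethylcyclohex-2-en-1-ylidene]-2-methylbut-2-enal | CC1=C[C@@H](O[Si](C)(C)C(C)(C)C)CC(C)(C)\C1=C/C=C(C)/C=O
F6 | step 12 | tributyl[(1E,3E,5E,7E,9E)-9-[(4S)-4-(tert-butyldimethylsilyloxy)-2,6,6-trimethylcyclohex-2-en-1-ylidene]-3,7-dimethylnona-1,3,5,7-tetraen-1-yl]stannane | CC1=C[C@@H](O[Si](C)(C)C(C)(C)C)CC(C)(C)\C1=C/C=C(C)/C=C/C=C(C)/C=C/[Sn](CCCC)(CCCC)CCCC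
F7 | step 12 | (3′S,6E,6′E)-3′-(tert-butyldimethylsilyloxy)-3,3-ethylenedioxy-4′,5′-didehydro-4,5′-retro-β,β-carotene | CC1=CC2(OCCO2)CC(C)(C)\C1=C/C=C(C)/C=C/C=C(C)/C=C/C=C/C(C)=C/C=C/C(C)=C/C=C3/C(C)=C[C@@H](O[Si](C)(C)C(C)(C)C)CC3(C)C
F8 | step 12 | (3′S,6E,6′E)-3′-(tert-butyldimethylsilyloxy)-4′,5′-didehydro-4,5′-retro-β,β-caroten-3-one | CC1=CC(=O)CC(C)(C)\C1=C/C=C(C)/C=C/C=C(C)/C=C/C=C/C(C)=C/C=C/C(C)=C/C=C3/C(C)=C[C@@H](O[Si](C)(C)C(C)(C)C)CC3(C)C
F9 | step 3 | rac-8-[(Z)-2-ethoxyethenyl]-7,9,9-trimethyl-1,4-dioxaspiro[4.5]dec-6-en-8-ol | CC1=CC2(OCCO2)CC(C)(C)C1(O)/C=C\OCC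
F0 | step 9 | none | none
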